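(The readings come from a simulation with made-up constants, noise included.)

A flat line holds no rate, so we take ours from the fall before it.

all flasks: J 0.050 M; temperature 25 °C
- Wednesday's: Q 0.050 M; the very flask that is asked about, followed so far
- flask: Q 0.0500 M; time 20 min

Wednesday's run (percent of the J charged)

| time / min | Z / % | J / % |
|---|---|---|
| 1.00 | 43.4 | 1.3 |
| 3.00 | 27.5 | 0.4 |
| 6.00 | 23.1 | 0.4 |
| 8.00 | 22.7 | 0.3 |
| 12.0 | 22.9 | 0.3 |

(readings scatter by 0.3 percentage points)

- noon: at 20 min take out 90 % of the Z then present, then wait 6.0 min
- summer: at 20 min raise the temperature by 20 K, then wait 6.0 min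
- midnight: change nothing and wait 6.0 min more
- dawn: at 20 min add J, 50.0 % of the amount charged, then wait 6.0 min

- percentages count the J that a species holds: one L or D counts as two
- what is taken out of Z is counted as made
- steps thought possible: J + Q -> G; J + Z -> D; 2 J <-> L; J -> Z; Z <-> E
- the earlier runs do not show what temperature does; that part of a forecast is a guess
- additions bring no volume worth counting

* Z, in percent of the J first charged, at 20 min
* the option that brings most further Z ("none" if no option brings more than 2 percentage points) (noon / summer / midnight / dawn / none)
* Z present, with what was taken out counted in, in percent of the J first charged, after summer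
* Z present, with what was taken out counted in, in percent of the J first charged, after midnight

In Wednesday's flask, J reads 0.4 % by 3.00 min, while Z falls from 43.4 % and flattens at about 22.8 %, the mean of the last two readings. We read this as Z ⇌ E coming to balance. The excess of Z over that level shrinks between the first two readings at an apparent 0.739 min⁻¹, which gives 0.938 min as the apparent relaxation half-life, the time in which Z covers half its remaining distance to the level. This is a reading from two scattered points, and J still reads 1.3 % at 1.00 min, so whatever still feeds Z in that window may make the Z ⇌ E step itself quicker than this figure.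

From the last fast reading to 20 min lie 18.1 half-lives, so we expect Z at the level then. The wait of 6.0 min is longer than this apparent half-life, and at 6.40 such half-lives we expect it to bring Z close to a new level, if the rate stays as read. The options are therefore judged by that level, which is thermodynamic control, and not by speed.

The forecast gives 22.8 % now, 22.8 % after midnight, 23 % after summer, and noon as best. Of summer it says “only K shifts, and its direction is unknown”.

The flask gives 22.8 % now and 22.8 % after midnight, as forecast. The two part on the temperature: summer reaches 42.8 %, so the best option is summer, with a gain of 20 percentage points against 15 points from noon and 12 points from dawn.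

    J + Q → G (k = 0.260 M⁻¹ s⁻¹, Ea = 53.0 kJ mol⁻¹)
    J + Z → D (k = 0.00870 M⁻¹ s⁻¹, Ea = 52.0 kJ mol⁻¹)
    2 J ⇌ L (K = 160 M⁻¹, k = 2.50 M⁻¹ s⁻¹, Ea = 50.0 kJ mol⁻¹, ΔH = −47.0 kJ mol⁻¹)
    J → Z (k = 0.180 s⁻¹, Ea = 79.0 kJ mol⁻¹)
    Z ⇌ E (K = 3.10, k = 0.0140 s⁻¹, Ea = 72.0 kJ mol⁻¹, ΔH = −38.0 kJ mol⁻¹)
    (constants at 25 °C)

Counted in Wednesday's apparent half-life, the midnight wait is 6.40 half-lives and gains 0 points, and the flask holds Z 22.8 % beside E 70.6 % at 200 min, as it held Z 22.8 % beside E 70.6 % at 20.0 min. The dawn flask gave a second portion of J, 50.0 % of the charge, the same 6.40 half-lives, and that portion returned 12 points of Z, about a quarter of itself, where the first charge stands at 22.8 %.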